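## Structural features

The target is a daucane-type hydroazulene. A cyclopentane (C3, C4, C5, C6, C7) is trans-fused through the C3–C7 bond to a cycloheptene (C1, C2, C3, C7, C8, C9, C10) whose only alkene is the trisubstituted C9=C10 carrying the C10 methyl. There are five stereocentres: C3 (all-carbon quaternary, angular methyl), C7 (ring-fusion CH), C6 (tertiary carbinol with isopropyl), C8 (CH–O-aroyl, next to C7) and C1 (CH–OAc, across the alkene from C8). The descriptors are 3R,3aS,4S,7S,8aR in azulene numbering, where 3 = C6, 3a = C7, 4 = C8, 7 = C1 and 8a = C3. In the flat drawing the C3 methyl and the C6 hydroxyl lie on the upper face; C7–H, the isopropyl group and both ester oxygens lie on the lower face, so the C8 and C1 oxygens are cis-1,4 across the alkene. Fragile groups are the two allylic esters, the free phenol, the acid-sensitive tertiary alcohol and, on the way, a β-oxygenated ketone open to retro-aldol cleavage and elimination. The real difficulty is the contiguous array C3(quaternary)–C7–C8 with a trans ring fusion, together with the need to tell apart two secondary allylic oxygens of similar reactivity. The key step uses the fact that C6, C7 and C3 are the carbonyl, α and β carbons of a cyclopentanone and that C8 is an aldol carbinol on C7.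

## Logic of the disconnections

**23 back to 18 and 21.** The phenol O–Si bond is restored (22) and the C8–O acyl bond is cut. The aroate is the most labile group and goes on last. This removes the aromatic part and leaves 18, with one free secondary alcohol. The forward esterification must take the secondary C8–OH and not the tertiary C6–OH, the phenol of the acid must be masked (21, from 19 via 20), and the final unmasking must leave two esters untouched.

**18 back to 16.** The C1–O acetyl bond is cut (17) and the C8 silyl ether is kept. The two allylic oxygens are told apart by the time at which they appear, not by reactivity. This leaves 16, whose only free secondary hydroxyl is at C1. Acetylation must spare C6–OH and the later desilylation must spare the acetate.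

**16 back to 15.** The C1–C10 bond is cut. C1 is a carbinol attached to an alkene carbon, the retron of an alkenylmetal addition to an aldehyde. The cut opens the seven-membered ring and leaves all other stereocentres on a single cyclopentane. The forward step needs a Z iodoalkene, a metalation that tolerates a free tertiary alcohol, a 7-exo closure, and facial control at C1.

**15 back to 12.** No skeletal bond is cut. The C1 aldehyde is traced through the primary alcohol 14 to the terminal carbon of a vinyl group on C3, because a vinyl group is what a conjugate addition can place on a quaternary carbon. The hydroboration must choose the vinyl group over the iodoalkene (via 13), and the oxidation must stop at the aldehyde.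

**12 back to 11.** The C6–isopropyl bond is cut. This turns the tertiary carbinol into the cyclopentanone that the key step delivers. The addition must beat enolisation, β-hydride reduction and halogen–metal exchange, and must come from the face of C7–H.

**11 back to 9.** The C2–Si bond is restored (10) and the O–Si bond at C8 is cut. Silicon on C2 is what makes the vinyl transfer efficient in the key step, and the C8 silyl ether protects the aldol. The acid protodesilylation is placed at the ketone stage because the later tertiary alcohol would ionise in acid; silylation must not trigger retro-aldol cleavage.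

**9 back to 7, 2 and 6.** The C2–C3 and C7–C8 bonds are cut. A functionalised cyclopentanone with three stereocentres falls apart into an achiral enone, a vinylmetal and an enal. The forward step must control the absolute configuration at C3, the regiochemistry of the enolate, the anti C7/C8 relation, and the face of C7.

**2 back to 1; 6 back to 3.** The C2–Al bond is cut (hydroalumination of 1). For 6, the aldehyde is traced to alcohol 5 and the C–I bond and Z geometry to alkyne 3 via 4. Both need defined regio- and stereochemistry of a hydroalumination.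

## Other disconnections considered

**Alternative 1:** The cut removes both C–O bonds at C8 and C1 and leads to the ring diene A1 (C8=C9–C10=C1). In the forward direction, singlet oxygen (O2, light, tetraphenylporphyrin) adds across C8 and C1 to give the endoperoxide A2, and O–O cleavage then frees the two hydroxyls.
- In its favour: the suprafacial cycloaddition fixes the cis-1,4 relation of the two oxygens by mechanism, two stereocentres arise in one cheap step, and approach from the face of C7–H (away from the angular methyl) would give the required face.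
- Against it: no C–C bond is formed, so A1 with C3, C6 and C7 already in place must come from elsewhere. The ene reaction at the trisubstituted alkene and base-induced rearrangement of A2 are competing paths. After O–O cleavage the two secondary allylic hydroxyls must be told apart by reactivity alone.
- Comparison: on the C1/C8 relative configuration this alternative is the better one, since the chosen plan relies on the conformation of a ring closure (step 10). On structure building and step economy the chosen plan is ahead, because its key step makes two C–C bonds and three stereocentres and differentiates the oxygens by timing.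

**Alternative 2:** The cut is at C9–C10 and C2–C3, giving the cyclopentenyl silyloxydiene A3 and the silyloxyvinyl diazo ester A4. In the forward direction Rh2(S-PTAD)4 generates the vinylcarbenoid, which cyclopropanates the enol-ether alkene of A3; Cope rearrangement of the cis-divinylcyclopropane gives A5.
- In its favour: one catalytic enantioselective step closes the seven-membered ring and sets quaternary C3. On ring construction it is better than the chosen key step, which closes no ring. On the origin of enantiocontrol (a chiral catalyst) the two are equal.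
- Against it: the Cope step must bond at a fully substituted cyclopentene carbon through a crowded boat transition state. Only one stereocentre results. C7 ends as an sp2 carbon, so the trans fusion, C8, C1 and C6 all remain open. The C10 ester must be taken down to a methyl group, two enol ethers must become stereodefined carbinols, and the C9=C10 alkene must be re-formed.
- Comparison: A5 has the full bicyclic carbon skeleton, but the oxidation state is wrong at four carbons. The number of corrective steps after the key step would probably exceed the ten steps that follow the chosen key step.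

**Alternative 3:** The cut is at C6–C7 of the five-membered ring and leads to the prochiral keto dialdehyde A6. In the forward direction proline forms an enamine with one of the two enantiotopic aldehyde arms, and the enamine carbon C7 attacks the isopropyl ketone (5-enolexo aldol) to give A7.
- In its favour: the tertiary carbinol with its isopropyl group forms without an organometallic addition to a hindered ketone, which is better than step 7 of the chosen plan. C3, C6 and C7 arise from an achiral open chain with a cheap, metal-free catalyst, which is also a point in its favour over the aluminium and copper reagents used here.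
- Against it: a hindered ketone is a poor, reversible aldol acceptor and dehydration threatens. The remote quaternary C3 is controlled only through the choice of arm. The required cis relation of C6–OH and the C7 formyl group is not the obvious preference of a hydrogen-bonded proline transition state. C7 stays epimerisable. A7 carries two aldehydes that must be differentiated, and the whole seven-membered ring with C8, C9, C10 and both carbinols is still to be built.
- Comparison: the chosen key step already contains C8 with its configuration and the C9=C10 unit. The alternative would need a comparable or larger number of steps to add them.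

Key step: step 4

**Remarks on the chemistry**
- L is a chiral bidentate N-heterocyclic carbene (4,5-diphenylimidazolin-2-ylidene with an N-aryl ortho-sulfonate arm), introduced as its silver complex Ag2L2. The enantiomer is chosen to give the 3S series of 9.
- Assumption: hydroalumination of 1 places aluminium on the silicon-bearing carbon, as is general for silyl alkynes.
- The descriptor at C3 changes from S (8, 9, 10) to R (11 onwards, except 13) only because the CIP priorities change; the geometry is the same throughout.

## Route

Step 1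
Reactants: 1 ethynyltrimethylsilane
Product: 2 diisobutyl[1-(trimethylsilyl)ethenyl]aluminium
Conditions: iBu2AlH (1.0 equiv), hexanes, 55 °C; solution used directly
Reagents that add atoms: diisobutylaluminium hydride, CC(C)C[AlH]CC(C)C
Why: Hydroalumination of a silyl alkyne; aluminium goes to the silicon-bearing carbon, which stabilises the C–Al carbon, and a hydrocarbon solvent disfavours deprotonation of the terminal alkyne.

Step 2
Reactants: 3 but-2-yn-1-ol
Product: 5 (Z)-3-iodobut-2-en-1-ol, via cyclic alkenylalanate 4 (not isolated)
Conditions: NaAlH2(OCH2CH2OMe)2, THF, 0 → 22 °C; then I2, −78 → 0 °C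
Reagents that add atoms: iodine, II
Why: Hydroxyl-directed trans-hydroalumination of a propargylic alcohol delivers hydride to C2 and aluminium to C3 within a five-membered oxaaluminacycle. Iodinolysis of the C–Al bond with retention puts iodine cis to the hydroxymethyl group, which is the Z alkene.

Step 3
Reactants: 5 (Z)-3-iodobut-2-en-1-ol
Product: 6 (Z)-3-iodobut-2-enal
Conditions: MnO2 (activated, excess), CH2Cl2, 22 °C, dark; filtered solution used at once
Reagents that add atoms: none
Why: Neutral heterogeneous oxidation of an allylic alcohol; the absence of acid and iodide and immediate use protect the Z geometry of the β-iodo enal.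

Step 4
Reactants: 7 3-methylcyclopent-2-en-1-one; 2 diisobutyl[1-(trimethylsilyl)ethenyl]aluminium; 6 (Z)-3-iodobut-2-enal
Product: 9 (2S,3S)-2-[(1R,2Z)-1-hydroxy-3-iodobut-2-en-1-yl]-3-methyl-3-[1-(trimethylsilyl)ethenyl]cyclopentan-1-one, via diisobutylaluminium enolate 8 (not isolated)
Conditions: Cu(OTf)2 (5 mol%), Ag2L2 (2.5 mol%), 2 (1.3 equiv), THF, −78 → −20 °C; then 6 (2.0 equiv), −78 °C; aq. KNaC4H4O6
Reagents that add atoms: none
Why: The 1-silylvinyl group passes from aluminium to the carbene-bound copper centre, adds to the β-carbon C3 of the aluminium-activated enone and leaves the regiodefined enolate 8 (C6–O–Al, C6=C7), which deprotonation could not give. The closest known reaction type is the copper-catalysed enantioselective conjugate addition of silyl-substituted vinylaluminium reagents to β-substituted cyclic enones, joined here to the aldol trapping of the metal enolate known from three-component enone couplings. No ring is closed; the step forms C2–C3 and C7–C8 and three stereocentres. C3 is set by the chiral carbene ligand (catalyst control). The enolate is E because it is held in the ring, and it should add to the aluminium-bound aldehyde through a closed six-membered chair transition state, which gives the anti C7/C8 relation. The aldehyde should approach C7 on the face opposite the bulky 1-silylvinyl group, cis to the C3 methyl, which is the arrangement of the later trans ring fusion. The step needs 1,2-addition to the aldehyde in preference to addition–elimination at the β-iodo enal, and retention of the Z alkene. Adding 6 at −78 °C only after the conjugate addition is complete, and keeping the excess of 2 small, should serve both.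

Step 5
Reactants: 9 (2S,3S)-2-[(1R,2Z)-1-hydroxy-3-iodobut-2-en-1-yl]-3-methyl-3-[1-(trimethylsilyl)ethenyl]cyclopentan-1-one
Product: 10 (2S,3S)-2-[(1R,2Z)-1-{[tert-butyl(dimethyl)silyl]oxy}-3-iodobut-2-en-1-yl]-3-methyl-3-[1-(trimethylsilyl)ethenyl]cyclopentan-1-one
Conditions: TBSOTf, 2,6-lutidine, CH2Cl2, −78 °C
Reagents that add atoms: tert-butyldimethylsilyl trifluoromethanesulfonate, CC(C)(C)[Si](C)(C)OS(=O)(=O)C(F)(F)F
Why: Silylation of the hindered aldol hydroxyl with a silyl triflate and a weak base at low temperature blocks retro-aldol cleavage and β-elimination. It also marks the C8 oxygen for the later aroate.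

Step 6
Reactants: 10 (2S,3S)-2-[(1R,2Z)-1-{[tert-butyl(dimethyl)silyl]oxy}-3-iodobut-2-en-1-yl]-3-methyl-3-[1-(trimethylsilyl)ethenyl]cyclopentan-1-one
Product: 11 (2S,3R)-2-[(1R,2Z)-1-{[tert-butyl(dimethyl)silyl]oxy}-3-iodobut-2-en-1-yl]-3-ethenyl-3-methylcyclopentan-1-one
Conditions: CF3CO2H (5 equiv), CH2Cl2, 0 → 22 °C
Reagents that add atoms: none
Why: Protodesilylation of a vinylsilane: ipso protonation at C2 gives a β-silyl-stabilised cation that loses silicon to trifluoroacetate, a reaction known for 1-silylvinyl groups on the β-quaternary carbon of cyclic ketones. It is done here, before the tertiary alcohol exists, because that alcohol would ionise in acid; the ketone, the iodoalkene and the hindered secondary silyl ether should tolerate dilute anhydrous acid.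

Step 7
Reactants: 11 (2S,3R)-2-[(1R,2Z)-1-{[tert-butyl(dimethyl)silyl]oxy}-3-iodobut-2-en-1-yl]-3-ethenyl-3-methylcyclopentan-1-one
Product: 12 (1R,2S,3R)-2-[(1R,2Z)-1-{[tert-butyl(dimethyl)silyl]oxy}-3-iodobut-2-en-1-yl]-3-ethenyl-3-methyl-1-(propan-2-yl)cyclopentan-1-ol
Conditions: iPrMgCl, CeCl3 (anhydrous), THF, −78 → −40 °C
Reagents that add atoms: isopropylmagnesium chloride, CC(C)[Mg]Cl
Why: Organocerium 1,2-addition to a hindered, enolisable cyclopentanone; cerium lowers the basicity and suppresses enolisation, β-hydride reduction and iodine–magnesium exchange. Attack should come from the face of C7–H, away from the C7 side chain and the pseudo-axial C3 methyl, which places the hydroxyl cis to the C3 methyl (6R in azulene terms 3R).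

Step 8
Reactants: 12 (1R,2S,3R)-2-[(1R,2Z)-1-{[tert-butyl(dimethyl)silyl]oxy}-3-iodobut-2-en-1-yl]-3-ethenyl-3-methyl-1-(propan-2-yl)cyclopentan-1-ol
Product: 14 (1R,2S,3R)-2-[(1R,2Z)-1-{[tert-butyl(dimethyl)silyl]oxy}-3-iodobut-2-en-1-yl]-3-(2-hydroxyethyl)-3-methyl-1-(propan-2-yl)cyclopentan-1-ol, via B-alkyl-9-borabicyclononane 13 (not isolated)
Conditions: 9-BBN, THF, 0 → 22 °C; then NaOH, H2O2, 0 °C
Reagents that add atoms: hydrogen peroxide, OO
Why: Anti-Markovnikov hydroboration–oxidation; 9-BBN reacts with the monosubstituted vinyl group far faster than with the trisubstituted, halogen-deactivated iodoalkene. Alkaline peroxide converts the C–B bond into the primary alcohol.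

Step 9
Reactants: 14 (1R,2S,3R)-2-[(1R,2Z)-1-{[tert-butyl(dimethyl)silyl]oxy}-3-iodobut-2-en-1-yl]-3-(2-hydroxyethyl)-3-methyl-1-(propan-2-yl)cyclopentan-1-ol
Product: 15 {(1R,2S,3R)-2-[(1R,2Z)-1-{[tert-butyl(dimethyl)silyl]oxy}-3-iodobut-2-en-1-yl]-3-hydroxy-1-methyl-3-(propan-2-yl)cyclopentyl}acetaldehyde
Conditions: PhI(OAc)2, TEMPO (10 mol%), CH2Cl2, 22 °C
Reagents that add atoms: none
Why: Nitroxyl-catalysed oxidation is selective for the primary alcohol and stops at the aldehyde. The tertiary alcohol cannot be oxidised, and its trans placement relative to the C2 arm rules out lactol formation.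

Step 10
Reactants: 15 {(1R,2S,3R)-2-[(1R,2Z)-1-{[tert-butyl(dimethyl)silyl]oxy}-3-iodobut-2-en-1-yl]-3-hydroxy-1-methyl-3-(propan-2-yl)cyclopentyl}acetaldehyde
Product: 16 (3R,3aS,4S,7S,8aR)-4-{[tert-butyl(dimethyl)silyl]oxy}-6,8a-dimethyl-3-(propan-2-yl)-1,2,3,3a,4,7,8,8a-octahydroazulene-3,7-diol
Conditions: CrCl2 (8 equiv), NiCl2 (2 mol%), DMSO/THF, 22 °C, 0.005 M
Reagents that add atoms: none
Why: Nozaki–Hiyama–Kishi reaction: zerovalent nickel inserts into the C10–I bond with retention of the Z geometry, and transmetalation to trivalent chromium gives an alkenylchromium that adds only to the aldehyde (7-exo-trig closure) and tolerates the free tertiary alcohol. The chromium-bound aldehyde oxygen is expected to sit pseudo-equatorial, away from the axial C3 methyl, so that C1–OH forms on the same face as the C8 oxygen (7S).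

Step 11
Reactants: 16 (3R,3aS,4S,7S,8aR)-4-{[tert-butyl(dimethyl)silyl]oxy}-6,8a-dimethyl-3-(propan-2-yl)-1,2,3,3a,4,7,8,8a-octahydroazulene-3,7-diol
Product: 17 (3R,3aS,4S,7S,8aR)-4-{[tert-butyl(dimethyl)silyl]oxy}-3-hydroxy-6,8a-dimethyl-3-(propan-2-yl)-1,2,3,3a,4,7,8,8a-octahydroazulen-7-yl acetate
Conditions: Ac2O, pyridine, DMAP (cat.), CH2Cl2, 0 → 22 °C
Reagents that add atoms: acetic anhydride, CC(=O)OC(C)=O
Why: DMAP-catalysed acylation of the secondary allylic C1 alcohol; the tertiary C6 alcohol is too hindered to react at ambient temperature and C8 is still silylated, so the acetate goes to C1 only.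

Step 12
Reactants: 17 (3R,3aS,4S,7S,8aR)-4-{[tert-butyl(dimethyl)silyl]oxy}-3-hydroxy-6,8a-dimethyl-3-(propan-2-yl)-1,2,3,3a,4,7,8,8a-octahydroazulen-7-yl acetate
Product: 18 (3R,3aS,4S,7S,8aR)-3,4-dihydroxy-6,8a-dimethyl-3-(propan-2-yl)-1,2,3,3a,4,7,8,8a-octahydroazulen-7-yl acetate
Conditions: HF·pyridine, pyridine, THF, 0 → 22 °C
Reagents that add atoms: none
Why: Fluoride cleavage of the secondary silyl ether under buffered, weakly acidic conditions, which leave the allylic acetate in place and do not promote acyl migration.

Step 13
Reactants: 19 4-hydroxybenzoic acid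
Product: 21 4-{[tert-butyl(dimethyl)silyl]oxy}benzoic acid, via bis-silylated benzoate 20 (not isolated)
Conditions: TBSCl (2.2 equiv), imidazole, DMF, 22 °C; then AcOH/THF/H2O, 22 °C
Reagents that add atoms: tert-butyldimethylsilyl chloride, CC(C)(C)[Si](C)(C)Cl
Why: Silylation of phenol and acid, then selective hydrolysis of the labile silyl ester by aqueous acetic acid. The masked phenol cannot compete as a nucleophile in the esterification.

Step 14
Reactants: 18 (3R,3aS,4S,7S,8aR)-3,4-dihydroxy-6,8a-dimethyl-3-(propan-2-yl)-1,2,3,3a,4,7,8,8a-octahydroazulen-7-yl acetate; 21 4-{[tert-butyl(dimethyl)silyl]oxy}benzoic acid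
Product: 22 (3R,3aS,4S,7S,8aR)-7-(acetyloxy)-3-hydroxy-6,8a-dimethyl-3-(propan-2-yl)-1,2,3,3a,4,7,8,8a-octahydroazulen-4-yl 4-{[tert-butyl(dimethyl)silyl]oxy}benzoate
Conditions: EDC·HCl, DMAP, CH2Cl2, 22 °C
Reagents that add atoms: none
Why: Steglich esterification: DMAP transfers the carbodiimide-activated acid to the secondary C8 alcohol with retention at C8. The tertiary C6 alcohol does not acylate, as in the selective esterification of related daucane diols.

Step 15
Reactants: 22 (3R,3aS,4S,7S,8aR)-7-(acetyloxy)-3-hydroxy-6,8a-dimethyl-3-(propan-2-yl)-1,2,3,3a,4,7,8,8a-octahydroazulen-4-yl 4-{[tert-butyl(dimethyl)silyl]oxy}benzoate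
Product: 23 (3R,3aS,4S,7S,8aR)-7-(acetyloxy)-3-hydroxy-6,8a-dimethyl-3-(propan-2-yl)-1,2,3,3a,4,7,8,8a-octahydroazulen-4-yl 4-hydroxybenzoate
Conditions: TBAF, AcOH (1:1), THF, 0 °C
Reagents that add atoms: none
Why: Fluoride cleaves the aryl silyl ether much faster than it attacks esters. Acetic acid buffers the phenoxide and suppresses acyl transfer or hydrolysis of the acetate and the aroate.

## Compound list

1 | ethynyltrimethylsilane | C#C[Si](C)(C)C | starting material
2 | diisobutyl[1-(trimethylsilyl)ethenyl]aluminium | C=C([Si](C)(C)C)[Al](CC(C)C)CC(C)C | intermediate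
3 | but-2-yn-1-ol | CC#CCO | starting material
4 | sodium 2,2-bis(2-methoxyethoxy)-3-methyl-2,5-dihydro-1,2-oxaaluminol-2-uide (cyclic alkenylalanate) | [Na+].COCCO[Al-]1(OCCOC)OCC=C1C | intermediate
5 | (Z)-3-iodobut-2-en-1-ol | OC/C=C(/C)I | intermediate
6 | (Z)-3-iodobut-2-enal | O=C/C=C(/C)I | intermediate
7 | 3-methylcyclopent-2-en-1-one | CC1=CC(=O)CC1 | starting material
8 | diisobutylaluminium (S)-3-methyl-3-[1-(trimethylsilyl)ethenyl]cyclopent-1-en-1-olate | CC(C)C[Al](CC(C)C)OC1=C[C@@](C)(C(=C)[Si](C)(C)C)CC1 | intermediate
9 | (2S,3S)-2-[(1R,2Z)-1-hydroxy-3-iodobut-2-en-1-yl]-3-methyl-3-[1-(trimethylsilyl)ethenyl]cyclopentan-1-one | O=C1CC[C@](C)(C(=C)[Si](C)(C)C)[C@H]1[C@@H](O)/C=C(/C)I | intermediate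
10 | (2S,3S)-2-[(1R,2Z)-1-{[tert-butyl(dimethyl)silyl]oxy}-3-iodobut-2-en-1-yl]-3-methyl-3-[1-(trimethylsilyl)ethenyl]cyclopentan-1-one | O=C1CC[C@](C)(C(=C)[Si](C)(C)C)[C@H]1[C@@H](O[Si](C)(C)C(C)(C)C)/C=C(/C)I | intermediate
11 | (2S,3R)-2-[(1R,2Z)-1-{[tert-butyl(dimethyl)silyl]oxy}-3-iodobut-2-en-1-yl]-3-ethenyl-3-methylcyclopentan-1-one | O=C1CC[C@](C)(C=C)[C@H]1[C@@H](O[Si](C)(C)C(C)(C)C)/C=C(/C)I | intermediate
12 | (1R,2S,3R)-2-[(1R,2Z)-1-{[tert-butyl(dimethyl)silyl]oxy}-3-iodobut-2-en-1-yl]-3-ethenyl-3-methyl-1-(propan-2-yl)cyclopentan-1-ol | C=C[C@@]1(C)CC[C@@](O)(C(C)C)[C@@H]1[C@@H](O[Si](C)(C)C(C)(C)C)/C=C(/C)I | intermediate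
13 | B-alkyl-9-borabicyclo[3.3.1]nonane adduct of 12 (boron on the terminal carbon C1) | C1CCC2CCCC1B2CC[C@@]1(C)CC[C@@](O)(C(C)C)[C@@H]1[C@@H](O[Si](C)(C)C(C)(C)C)/C=C(/C)I | intermediate
14 | (1R,2S,3R)-2-[(1R,2Z)-1-{[tert-butyl(dimethyl)silyl]oxy}-3-iodobut-2-en-1-yl]-3-(2-hydroxyethyl)-3-methyl-1-(propan-2-yl)cyclopentan-1-ol | OCC[C@@]1(C)CC[C@@](O)(C(C)C)[C@@H]1[C@@H](O[Si](C)(C)C(C)(C)C)/C=C(/C)I | intermediate
15 | {(1R,2S,3R)-2-[(1R,2Z)-1-{[tert-butyl(dimethyl)silyl]oxy}-3-iodobut-2-en-1-yl]-3-hydroxy-1-methyl-3-(propan-2-yl)cyclopentyl}acetaldehyde | O=CC[C@@]1(C)CC[C@@](O)(C(C)C)[C@@H]1[C@@H](O[Si](C)(C)C(C)(C)C)/C=C(/C)I | intermediate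
16 | (3R,3aS,4S,7S,8aR)-4-{[tert-butyl(dimethyl)silyl]oxy}-6,8a-dimethyl-3-(propan-2-yl)-1,2,3,3a,4,7,8,8a-octahydroazulene-3,7-diol | O[C@H]1C[C@@]2(C)CC[C@@](O)(C(C)C)[C@@H]2[C@@H](O[Si](C)(C)C(C)(C)C)C=C1C | intermediate
17 | (3R,3aS,4S,7S,8aR)-4-{[tert-butyl(dimethyl)silyl]oxy}-3-hydroxy-6,8a-dimethyl-3-(propan-2-yl)-1,2,3,3a,4,7,8,8a-octahydroazulen-7-yl acetate | CC(=O)O[C@H]1C[C@@]2(C)CC[C@@](O)(C(C)C)[C@@H]2[C@@H](O[Si](C)(C)C(C)(C)C)C=C1C | intermediate
18 | (3R,3aS,4S,7S,8aR)-3,4-dihydroxy-6,8a-dimethyl-3-(propan-2-yl)-1,2,3,3a,4,7,8,8a-octahydroazulen-7-yl acetate | CC(=O)O[C@H]1C[C@@]2(C)CC[C@@](O)(C(C)C)[C@@H]2[C@@H](O)C=C1C | intermediate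
19 | 4-hydroxybenzoic acid | OC(=O)c1ccc(O)cc1 | starting material
20 | tert-butyl(dimethyl)silyl 4-{[tert-butyl(dimethyl)silyl]oxy}benzoate | CC(C)(C)[Si](C)(C)OC(=O)c1ccc(O[Si](C)(C)C(C)(C)C)cc1 | intermediate
21 | 4-{[tert-butyl(dimethyl)silyl]oxy}benzoic acid | OC(=O)c1ccc(O[Si](C)(C)C(C)(C)C)cc1 | intermediate
22 | (3R,3aS,4S,7S,8aR)-7-(acetyloxy)-3-hydroxy-6,8a-dimethyl-3-(propan-2-yl)-1,2,3,3a,4,7,8,8a-octahydroazulen-4-yl 4-{[tert-butyl(dimethyl)silyl]oxy}benzoate | CC(=O)O[C@H]1C[C@@]2(C)CC[C@@](O)(C(C)C)[C@@H]2[C@@H](OC(=O)c2ccc(O[Si](C)(C)C(C)(C)C)cc2)C=C1C | intermediate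
23 | (3R,3aS,4S,7S,8aR)-7-(acetyloxy)-3-hydroxy-6,8a-dimethyl-3-(propan-2-yl)-1,2,3,3a,4,7,8,8a-octahydroazulen-4-yl 4-hydroxybenzoate | CC(=O)O[C@H]1C[C@@]2(C)CC[C@@](O)(C(C)C)[C@@H]2[C@@H](OC(=O)c2ccc(O)cc2)C=C1C | target

## Step count and risk

Total step count: 15. Longest linear sequence: 13 steps (3 to 23 through steps 2, 3, 4, 5, 6, 7, 8, 9, 10, 11, 12, 14 and 15).

**Step 4 (key step).** The most likely failure is slow or unselective aldol trapping. The aluminium enolate next to the new quaternary centre is hindered and weakly nucleophilic, residual vinylalane can consume the aldehyde, and the Z iodoenal can isomerise or undergo addition–elimination under Lewis-acidic conditions. Facial control at C7 could also be eroded by reversible aldolisation.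
Fallback: separate the two events. Starting from 7 and 2, the conjugate addition is run alone and enolate 8 is trapped with Me3SiOTf to give the trimethylsilyl enol ether F1, which is isolated. MeLi in THF at 0 °C then releases the lithium enolate F2, which is treated with 6 at −78 °C (closed transition state, anti) and returns to the route at 9.

**Step 6.** The risks are loss of the C8 silyl ether, acid-promoted β-elimination or epimerisation at C7 through the enol, and cationic rearrangement in place of clean ipso protonation.
Fallback: keep silicon and spend the C–Si bond later without acid. Starting from 10, iPrMgCl/CeCl3 gives the silylvinyl carbinol F3. BH3·THF at 0 °C followed by NaOH/H2O2 (boron at the terminal carbon, β to silicon) gives the β-hydroxysilane F4 as a mixture at the silyl-bearing carbon. Swern oxidation ((COCl)2, DMSO, Et3N) gives the α-silyl aldehyde F5, whose C–Si bond is cleaved by K2CO3 in MeOH through the enolate. The sequence returns to the route at 15.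

**Step 7.** Enolisation or β-hydride reduction of the hindered ketone may win over addition, or the reagent may approach from the wrong face.
Fallback: use an sp2 nucleophile without β-hydrogen and saturate it later. Starting from 11, 2-propenylmagnesium bromide/CeCl3 gives the isopropenyl carbinol F6. Disiamylborane (selective for the monosubstituted vinyl group over the 1,1-disubstituted one) followed by NaBO3 gives the isopropenyl diol F7. Diimide (2-nitrobenzenesulfonohydrazide, Et3N) reduces the isopropenyl group without touching the iodoalkene and returns to the route at 14.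

**Step 10.** Poor facial selectivity at C1 is the main risk, because only the conformation of the closing ring controls it. Premature protonation of the alkenylchromium during a slow seven-membered closure is the second.
Fallback: correct C1 by substitution. Starting from 15, if closure favours the C1 epimer F8, a Mitsunobu reaction with acetic acid (PPh3, diisopropyl azodicarboxylate, THF, 0 °C) inverts C1 and installs the acetate in one operation, returning to the route at 17.

## Further compounds

F1 | step 4 | (S)-trimethyl({3-methyl-3-[1-(trimethylsilyl)ethenyl]cyclopent-1-en-1-yl}oxy)silane | C[Si](C)(C)OC1=C[C@@](C)(C(=C)[Si](C)(C)C)CC1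
F2 | step 4 | lithium (S)-3-methyl-3-[1-(trimethylsilyl)ethenyl]cyclopent-1-en-1-olate | [Li]OC1=C[C@@](C)(C(=C)[Si](C)(C)C)CC1
F3 | step 6 | (1R,2S,3S)-2-[(1R,2Z)-1-{[tert-butyl(dimethyl)silyl]oxy}-3-iodobut-2-en-1-yl]-3-methyl-1-(propan-2-yl)-3-[1-(trimethylsilyl)ethenyl]cyclopentan-1-ol | C=C([Si](C)(C)C)[C@@]1(C)CC[C@@](O)(C(C)C)[C@@H]1[C@@H](O[Si](C)(C)C(C)(C)C)/C=C(/C)I
F4 | step 6 | (1R,2S,3S)-2-[(1R,2Z)-1-{[tert-butyl(dimethyl)silyl]oxy}-3-iodobut-2-en-1-yl]-3-[2-hydroxy-1-(trimethylsilyl)ethyl]-3-methyl-1-(propan-2-yl)cyclopentan-1-ol (mixture at the silyl-bearing carbon) | OCC([Si](C)(C)C)[C@@]1(C)CC[C@@](O)(C(C)C)[C@@H]1[C@@H](O[Si](C)(C)C(C)(C)C)/C=C(/C)I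
F5 | step 6 | 2-{(1S,2S,3R)-2-[(1R,2Z)-1-{[tert-butyl(dimethyl)silyl]oxy}-3-iodobut-2-en-1-yl]-3-hydroxy-1-methyl-3-(propan-2-yl)cyclopentyl}-2-(trimethylsilyl)acetaldehyde (mixture at the silyl-bearing carbon) | O=CC([Si](C)(C)C)[C@@]1(C)CC[C@@](O)(C(C)C)[C@@H]1[C@@H](O[Si](C)(C)C(C)(C)C)/C=C(/C)I
F6 | step 7 | (1S,2S,3R)-2-[(1R,2Z)-1-{[tert-butyl(dimethyl)silyl]oxy}-3-iodobut-2-en-1-yl]-3-ethenyl-3-methyl-1-(prop-1-en-2-yl)cyclopentan-1-ol | C=C[C@@]1(C)CC[C@@](O)(C(C)=C)[C@@H]1[C@@H](O[Si](C)(C)C(C)(C)C)/C=C(/C)I
F7 | step 7 | (1S,2S,3R)-2-[(1R,2Z)-1-{[tert-butyl(dimethyl)silyl]oxy}-3-iodobut-2-en-1-yl]-3-(2-hydroxyethyl)-3-methyl-1-(prop-1-en-2-yl)cyclopentan-1-ol | OCC[C@@]1(C)CC[C@@](O)(C(C)=C)[C@@H]1[C@@H](O[Si](C)(C)C(C)(C)C)/C=C(/C)I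
F8 | step 10 | (3R,3aS,4S,7R,8aR)-4-{[tert-butyl(dimethyl)silyl]oxy}-6,8a-dimethyl-3-(propan-2-yl)-1,2,3,3a,4,7,8,8a-octahydroazulene-3,7-diol | O[C@@H]1C[C@@]2(C)CC[C@@](O)(C(C)C)[C@@H]2[C@@H](O[Si](C)(C)C(C)(C)C)C=C1C
A1 | alternative 1 | triethyl{[(3R,3aR,8aR)-6,8a-dimethyl-3-(propan-2-yl)-1,2,3,3a,8,8a-hexahydroazulen-3-yl]oxy}silane (ring diene C8=C9–C10=C1) | CC1=CC[C@@]2(C)CC[C@@](O[Si](CC)(CC)CC)(C(C)C)[C@@H]2C=C1
A2 | alternative 1 | (3R,3aS,4S,7S,8aR)-4,7-epidioxy-6,8a-dimethyl-3-(propan-2-yl)-3-[(triethylsilyl)oxy]-1,2,3,3a,4,7,8,8a-octahydroazulene (C8,C1-endoperoxide) | CC1=C[C@@H]2OO[C@H]1C[C@@]3(C)CC[C@@](O[Si](CC)(CC)CC)(C(C)C)[C@H]23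
A3 | alternative 2 | tert-butyl(dimethyl){[1-(7-methyl-1,4-dioxaspiro[4.4]non-6-en-6-yl)ethenyl]oxy}silane | C=C(O[Si](C)(C)C(C)(C)C)C1=C(C)CCC12OCCO2
A4 | alternative 2 | methyl 3-{[tert-butyl(dimethyl)silyl]oxy}-2-diazobut-3-enoate | COC(=O)C(=[N+]=[N-])C(=C)O[Si](C)(C)C(C)(C)C
A5 | alternative 2 | hydroazulene bis(tert-butyldimethylsilyl enol ether) methyl ester with the C6 ethylene ketal (enol ethers at C1 and C8, ester on C10, C3 configured as in 23) | COC(=O)C1=C(O[Si](C)(C)C(C)(C)C)C[C@@]2(C)CCC3(OCCO3)C2=C(O[Si](C)(C)C(C)(C)C)C1
A6 | alternative 3 | 3-methyl-3-(4-methyl-3-oxopentyl)pentanedial | CC(C)C(=O)CCC(C)(CC=O)CC=O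
A7 | alternative 3 | (1R,2R,5R)-2-hydroxy-5-methyl-5-(2-oxoethyl)-2-(propan-2-yl)cyclopentane-1-carbaldehyde | O=CC[C@@]1(C)CC[C@@](O)(C(C)C)[C@@H]1C=O
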